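The maple run ended, at 12.0 h, with L at 77.0 % inside G at 100.3 % (G counts its L), and two chemists read that pair differently before the new flask was run.

common to all: E 0.20 M; Z 0.14 mM

| charge | X | remark | time |
|---|---|---|---|
| larch | 0.13 M (fed, over 20 min) | run made earlier; the fed solution adds 0.50 times the starting volume |  |
| maple | 0.52 M (fed, over 20 min) | run made earlier; the fed solution adds 0.50 times the starting volume |  |
| flask | 0.260 M (fed, over 20 min) | the fed solution adds 0.50 times the starting volume | 10 h |

| run | time / h | G / % | L / % |
|---|---|---|---|
| larch | 2.00 | 20.8 | 10.7 |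
| larch | 4.00 | 33.4 | 13.1 |
| larch | 6.00 | 37.4 | 12.6 |
| larch | 8.00 | 41.1 | 11.2 |
| larch | 10.0 | 43.6 | 9.0 |
| larch | 12.0 | 48.2 | 12.9 |
| maple | 2.00 | 61.1 | 49.1 |
| maple | 4.00 | 80.7 | 67.7 |
| maple | 6.00 | 91.1 | 71.6 |
| maple | 8.00 | 93.9 | 72.1 |
| maple | 10.0 | 96.6 | 75.2 |
| maple | 12.0 | 100.3 | 77.0 |

(each reading ± 1 percentage point)

- G is meant together with its L
- every charge counts on the volume at the start, and the solution that is fed holds the whole dose
- the numbers in the tables scatter with a standard deviation of 1 percentage point

- the G in the flask at 10 h, as a percentage of the E charged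
- the L in the flask at 10 h, as a percentage of the E charged
- the E in the flask at 10 h, as a percentage of the E charged
- concentration of X at 10 h, in M

The first chemist holds that each G keeps one X, so every E costs two X and X is the limiting reagent. On that view the flask stops with G and L both at 65.0 % of the E charged, and the maple pair is the evidence.

The second chemist answers from the larch run. There the same view stops at 32.5 %, yet G reached 48.2 %, with L at 12.9 %. So L must depend on how much X is free.

My own reckoning takes free X as the charge less G less L, over the volume swollen by the feed. By that reckoning the maple run ends with free X at 0.110 M. Free X times unbound G over L then reads 0.0334 M, the crossing concentration: the free X at which L equals unbound G, which is the dissociation constant of L. The larch run at 4.00 h reads 0.0382 M. While the binding keeps pace, L is G times free X over free X plus the crossing.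

The forecast is the second chemist's: G 72 %, L 34 %, E 28 %, X 0.032 M, on the ground that “L is a fast reversible adduct”. Its binding constant, 27 per molar, stands beside my 29.9 M⁻¹. Its free X lies just under my crossing.

The flask gives G 74.0 %, L 34.0 %, E 26.0 % and X 0.0293 M, so G has passed the first chemist's stop and the forecast stands.

    X + J → Q (k = 2.00 M⁻¹ s⁻¹)
    E + Z ⇌ J (K = 5.50 M⁻¹, k = 7.50 M⁻¹ s⁻¹)
    X + G ⇌ L, settled at all times (K = 29.0 M⁻¹)
    Q ⇌ Z + G (K = 0.190 M, k = 14.0 s⁻¹)

At 5.00 h the flask still held X at 0.0478 M, above the crossing, with L at 34.6 % and G at 59.6 %. At the asked time the rule gives the flask L 34.6 %. The first view comes nearer in the neighbour charged with 3.5 × 10⁻⁵ M of Z, where X stands at 0.0751 M, above the crossing, and L makes up a larger share of G than in the flask. There the rule gives 30.2 % out of G at 43.7 %, and that neighbour holds L at 30.0 %.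

The data stem from a simulated flask from invented constants.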